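## Structural features

The target is a cis-fused decalin joined through a two-carbon chain to a 1,2-dioxane: ring A is C4a–C5–C6–C7–C8–C8a, ring B is C1–C2–C3–C4–C4a–C8a, the chain C1′–C2′ leaves C2 and ends at C3′ of ring C (C3′–C4′–C5′–C6′–O–O), and C6′ carries the CH(CH3)CO2H group (C7′, C8′). Ring B holds the quaternary C1 (gem-dimethyl) between the stereocentres C8a and C2, with C4a next to C8a; H-2, H-4a and H-8a lie on one face, so the side chain is cis to C5 and C8 (2R, 4aS, 8aS). The second set of stereocentres is remote from the first: the fully substituted peroxy carbon C3′ (S, its methyl cis to the acid arm across ring C) and the vicinal pair C6′ (R) and C7′ (R), whose C–O and C–CH3 bonds are anti. The fragile groups are the O–O bond (reducing agents, phosphines, low-valent metals, base-induced Kornblum–DeLaMare cleavage through H-6′), the two exocyclic 1,1-disubstituted alkenes at C3 and C6 (acid, electrophilic oxidants, diimide or hydrogen), the α-centre C7′ of the acid, and C2 whenever C3 is a ketone. One real difficulty is the C1–C2 bond, which joins a quaternary to a tertiary carbon and must be made with control of three stereocentres on a cis ring fusion. The other is C3′: its two alkyl arms (CH3 and CH2CH2R) are sterically alike, so no conformational bias can set it and only a stereospecific C–O bond formation will serve, at a stage where both alkenes are already present. The key step uses the fact that ring B, once C3 carries oxygen, is the cyclohexene of a Diels–Alder adduct between the 2-silyloxydiene C4a=C4–C3(OSi)=C2 and the alkene C8a=C1, which can be conjugated to a C8 carbonyl in the four-carbon tether C5–C8 that becomes ring A, with an oxygen at C6 (later C=CH2) as a temporary stereocentre.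

## Logic of the disconnections

49 ⇒ 47 (through 48). The O–C6′ bond of ring C is cut. The C6′ oxygen and the carboxyl group are 1,3-related, so both can come from one four-membered lactone that the peroxide oxygen opens at C6′. Ring C and the free acid then appear together and no protecting group or redox step is needed after the O–O ring exists. The forward step must be a clean backside attack at C6′ (inversion) by a tertiary peroxide oxygen, in preference to acyl attack or elimination, without touching the alkenes.

47 ⇒ 45 + 46. The C6′–C7′ and O–C8′ bonds are cut (ketene–aldehyde [2+2]). One catalytic asymmetric step sets C6′ and C7′ together, independently of the remote C3′. Two stereocentres and three carbons are removed. The catalyst must override any influence of C3′, and the silyl peroxide must survive an amine base and LiClO4.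

45 ⇒ 44 ⇒ 42 + 43. The C4′–C5′ bond is cut as an alkene made by Wittig reaction on an aldehyde that has no α-hydrogen. Two carbons are removed. The forward sequence must reduce only the conjugated C=C beside two isolated alkenes and an O–O bond, which calls for organocatalytic hydride transfer.

42 ⇒ 41 ⇒ 40 ⇒ 38 + 39. The C3′–OO bond is cut, and the C4′ aldehyde is traced to a glycol. Invertive opening of an epoxide is the dependable stereospecific route to a tertiary hydroperoxide. The epoxide oxygen left on C4′ is then used up by excising the hydroxymethyl carbon, which turns C4′ into the aldehyde. C3′ is thereby reduced to an epoxide stereocentre. Attack must occur only at the tertiary carbon, with inversion, and the exocyclic alkenes must stay inert; 41 must be protected at once.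

38 ⇒ 36 ⇒ 35 ⇒ 32. The epoxide C–O bonds, the C3′–CH3 bond and the C4′–CH2OH bond are cut. Hydroxyl-directed asymmetric epoxidation is chemoselective beside unfunctionalised alkenes, and syn carbometalation of a terminal alkyne gives a single trisubstituted alkene geometry. The demand is one alkene isomer and reagent-controlled face selection.

32 ⇒ 30 ⇒ 29 ⇒ 28. The C3′≡C4′ bond (one-carbon homologation), the C3′ oxidation level and the benzyl ether O–C bond are cut. These are standard operations that must leave the exocyclic alkenes alone.

28 ⇒ 26 ⇒ 25 ⇒ 24. Both exocyclic C=CH2 bonds are cut to carbonyls, the C6 carbonyl to a carbinol and the C3 carbonyl to its silyl enol ether. The alkenes are placed before any peroxide exists, because the methylenating reagent would destroy an O–O bond. The forward steps must be non-basic so that C2, α to the C3 ketone, is not epimerised.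

24 ⇒ 23 ⇒ 20 ⇒ 19. A C8–H bond is traced back to the C8 carbonyl that activates the dienophile. The carbonyl must be reduced before it epimerises C8a, and the deoxygenation must tolerate the enol ether.

19 ⇒ 18. The C4a–C8a and C1–C2 bonds are cut. Two rings, two C–C bonds and three stereocentres are removed, leaving an acyclic chain with one stereocentre. The forward step must be endo-selective and face-selective and must form a quaternary carbon. A re-derivation of the descriptors shows that 19 carries C2, C4a and C8a in the sense of 49, and that the E,Z geometry and the 6S centre of 18 map onto it, so no structure needed correction.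

18 ⇒ 16 + 17. The C8–C8a bond is cut (acyl–alkenyl). The enone is unveiled last, so that only one ketone is present when the silyl enol ether is made. No C8 carbinol then has to be unmasked and oxidised beside the silyl dienol ether, which improves the access to 18 without changing the disconnection. The organometallic reagent must leave the dienol ether intact.

16 ⇒ 14 ⇒ 13 + 7. The enol O–Si bond and the C4a=C4 bond (cross-metathesis) are cut. The forward steps need α′-regioselective, Z-selective enolisation and E-selective metathesis.

13 ⇒ 11 ⇒ 10 ⇒ 9 + 6, and 9 ⇒ 8. The O–Si bond, the amide C–N bond and the C5–C4a bond (epoxide opening) are cut, and the epoxide is traced to a chlorohydrin from the chiral pool, which supplies C6.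

7 ⇒ 5 + 6, 5 ⇒ 3 + 4, 3 ⇒ 1 + 2. The ketone C–C bond, the ether O–C bond and the amide C–N bond are cut back to a lactone.

## Other disconnections considered

Alternative 1: The cut is through C4a–C5 and C8–C8a, so ring A alone is made, by an intermolecular Diels–Alder reaction of 2-(trimethylsilyloxy)buta-1,3-diene A1 with (5R)-5-(l-menthyloxy)furan-2(5H)-one A2 to give the cis-fused lactone acetal A3.
- In its favour: the dienophile is cis-locked, so the cis fusion is automatic. The menthyloxy group shields one face, so the absolute sense of C4a and C8a comes from a resident, removable auxiliary and not from a tether conformation. Both dienophile termini are unhindered, so the addition should be easy. The enol ether places the C6 oxygen without a temporary stereocentre.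
- Against it here: A3 contains neither ring B nor C2. Its lactone carbonyl must become the quaternary C1 and its acetal carbon C4, so the C1–C2 bond, the gem-dimethyl group, the C3 oxygen and the C2 stereocentre all remain. The regiochemistry (silyloxy at C6, not C7) rests on the para preference of a 2-substituted diene.
- Comparison: on structure the chosen step forms two rings, two C–C bonds and three stereocentres, including the bond to the quaternary carbon, whereas A3 has one ring and two stereocentres. On mechanism the alternative is the better: auxiliary-controlled facial selectivity and an unhindered dienophile are more secure than the slow, tether-controlled addition of 18. On supply of starting materials it is at least the equal. On step economy after the key step the chosen plan is ahead, because the hardest bond is already made.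

Alternative 2: The cut is the C2–C3 bond of ring B. The phenyl selenoester A4 is a cis-1,2-disubstituted cyclohexane that already carries the C4–C3 arm on C4a and the quaternary C1 with an enoate on C8a. (Me3Si)3SiH/AIBN converts it into an acyl radical that adds 6-exo to the enoate β-carbon, giving the decalin-3-one A5.
- In its favour: acyl radical 6-exo additions to acrylate-type acceptors are fast, neutral and have early transition states that tolerate the neighbouring quaternary carbon. The C3 carbonyl arrives directly, ready for methylenation, and C6 can travel as a ketal.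
- Against it here: one bond and one stereocentre are made. The configuration at C2 would depend on the conformation of the chair-like radical transition state on a cis-fused ring and is not secured by any element of A4; C2 is also epimerisable next to the new ketone. The ring fusion and the quaternary centre must be built beforehand by other chemistry. The arm on C2 arrives as CH2CO2Me and lacks C3′.
- Comparison: in sheer reactivity this closure is the equal or the better of the chosen one (no forcing conditions), and in the functional-group outcome at C3 it is the equal. On structure it does much less (no ring A, no control of the fusion). On stereocontrol at C2 it is weaker than geometry transfer from a Z enol ether. On step economy it is worse, because A4 itself needs a multistep stereocontrolled synthesis.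

Alternative 3: The cut is the C4a–C8a bond. The Z ten-membered allylic lactone A6 is converted into its silyl ketene acetal (LDA, TBSCl) and rearranges on warming (Ireland–Claisen ring contraction) to the cis-2-isopropenylcyclohexanecarboxylic acid A7, in which the carboxyl carbon is C4 and the isopropenyl carbon is C1.
- In its favour: the [3,3] shift is concerted, runs at or below room temperature and, for a medium-ring lactone, can only pass through a boat-like transition state, which turns the Z alkene into the cis relation of C4a and C8a. The silyloxy centre at C6 plays the same temporary role as in the chosen plan. No hindered bond is formed.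
- Against it here: A6 needs a macrolactonisation of a seco-acid with a Z trisubstituted allylic alcohol. A7 has ring A only and C1 is still trigonal with one methyl group, so the quaternary centre, the C1–C2 bond, ring B and C2 remain, and a further cyclisation with an open outcome at C2 would be required.
- Comparison: on mechanism and on certainty of the cis fusion the rearrangement is the equal or the better of the cycloaddition. On the use of the temporary C6 stereocentre the two are equal. On structure the chosen step delivers far more (both rings, C2, the quaternary C1). On step economy the alternative is longer both before (macrocycle) and after (ring B) its key step.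

Key step: step 11

Remark on notation: decalin atoms are numbered as in the first section; side-chain atoms are C1′–C8′; TBS = tert-butyldimethylsilyl, PMB = 4-methoxybenzyl, Dec = (2R,4aS,8aS)-1,1-dimethyl-3,6-dimethylidenedecahydronaphthalen-2-yl.

Assumption: in step 27 the quinine-derived silyl ether is taken to give the (3R,4S) lactone, by analogy with the sense of quinine-catalysed ketene–aldehyde cycloadditions; should it favour the antipode, the pseudoenantiomeric quinidine ether is used with no other change.

## Route

Step 1
Reactants: 1 δ-valerolactone; 2 N,O-dimethylhydroxylamine hydrochloride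
Product: 3 5-hydroxy-N-methoxy-N-methylpentanamide
Conditions: MeNH(OMe)·HCl, iPrMgCl, THF, −20 → 0 °C
Reagents that add atoms: N,O-dimethylhydroxylamine hydrochloride (CNOC.Cl)
Why: Aminolysis of the lactone by the magnesium amide (Weinreb amide formation) opens the ring at the acyl carbon; the primary alkoxide does not re-close at this temperature.

Step 2
Reactants: 3 5-hydroxy-N-methoxy-N-methylpentanamide; 4 4-methoxybenzyl chloride
Product: 5 N-methoxy-5-[(4-methoxybenzyl)oxy]-N-methylpentanamide
Conditions: NaH, PMBCl, Bu4NI (cat.), THF/DMF, 0 °C → rt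
Reagents that add atoms: 4-methoxybenzyl chloride (COc1ccc(CCl)cc1)
Why: Williamson etherification of the primary alkoxide; the tertiary amide has no acidic N–H and tolerates NaH at 0 °C.

Step 3
Reactants: 5 N-methoxy-5-[(4-methoxybenzyl)oxy]-N-methylpentanamide; 6 vinylmagnesium bromide
Product: 7 7-[(4-methoxybenzyl)oxy]hept-1-en-3-one
Conditions: CH2=CHMgBr, THF, −20 → 0 °C; inverse quench into cold aq. NH4Cl
Reagents that add atoms: vinylmagnesium bromide (C=C[Mg]Br)
Why: Grignard acylation stops at the chelated tetrahedral adduct of the Weinreb amide, so the vinyl ketone appears only on quench; the cold inverse quench limits conjugate addition of the released amine.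

Step 4
Reactants: 8 ethyl (3R)-4-chloro-3-hydroxybutanoate
Product: 9 ethyl [(2R)-oxiran-2-yl]acetate
Conditions: Ag2O, DME, 60 °C
Reagents that add atoms: none
Why: Silver-assisted intramolecular Williamson closure of the halohydrin with retention at the carbinol carbon; no soluble base is present to isomerise the β,γ-epoxy ester to the γ-hydroxy enoate.

Step 5
Reactants: 9 ethyl [(2R)-oxiran-2-yl]acetate; 6 vinylmagnesium bromide
Product: 10 ethyl (3S)-3-hydroxyhex-5-enoate
Conditions: CH2=CHMgBr, CuI (10 mol %), THF, −40 °C
Reagents that add atoms: vinylmagnesium bromide (C=C[Mg]Br)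
Why: Copper-catalysed SN2 opening of the terminal epoxide at its CH2 carbon is faster than ester attack at −40 °C; the carbinol centre is untouched and becomes C6 (the descriptor changes only through priorities).

Step 6
Reactants: 10 ethyl (3S)-3-hydroxyhex-5-enoate; 2 N,O-dimethylhydroxylamine hydrochloride
Product: 11 (3S)-3-hydroxy-N-methoxy-N-methylhex-5-enamide
Conditions: MeNH(OMe)·HCl, iPrMgCl (excess), THF, −20 → 0 °C
Reagents that add atoms: N,O-dimethylhydroxylamine hydrochloride (CNOC.Cl)
Why: Weinreb amidation of the ester by the magnesium amide; the β-alkoxide formed first is not eliminated at this temperature.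

Step 7
Reactants: 11 (3S)-3-hydroxy-N-methoxy-N-methylhex-5-enamide; 12 tert-butyldimethylsilyl chloride
Product: 13 (3S)-3-[(tert-butyldimethylsilyl)oxy]-N-methoxy-N-methylhex-5-enamide
Conditions: TBSCl, imidazole, DMF, rt
Reagents that add atoms: tert-butyldimethylsilyl chloride (CC(C)(C)[Si](C)(C)Cl)
Why: Imidazole-catalysed silylation of the secondary alcohol; the same silyl group is used later on the enol so that both fall in one operation.

Step 8
Reactants: 13 (3S)-3-[(tert-butyldimethylsilyl)oxy]-N-methoxy-N-methylhex-5-enamide; 7 7-[(4-methoxybenzyl)oxy]hept-1-en-3-one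
Product: 14 (3S,5E)-3-[(tert-butyldimethylsilyl)oxy]-N-methoxy-11-[(4-methoxybenzyl)oxy]-N-methyl-7-oxoundec-5-enamide
Conditions: second-generation Hoveyda–Grubbs catalyst (5 mol %), 7 (2 equiv), CH2Cl2, 40 °C
Reagents that add atoms: 7-[(4-methoxybenzyl)oxy]hept-1-en-3-one (C=CC(=O)CCCCOCc1ccc(OC)cc1)
Why: Olefin cross-metathesis of a terminal alkene with an electron-poor vinyl ketone is selective for the cross product and gives the E enone under thermodynamic control.

Step 9
Reactants: 14 (3S,5E)-3-[(tert-butyldimethylsilyl)oxy]-N-methoxy-11-[(4-methoxybenzyl)oxy]-N-methyl-7-oxoundec-5-enamide; 15 tert-butyldimethylsilyl trifluoromethanesulfonate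
Product: 16 (3S,5E,7Z)-3,7-bis[(tert-butyldimethylsilyl)oxy]-N-methoxy-11-[(4-methoxybenzyl)oxy]-N-methylundeca-5,7-dienamide
Conditions: TBSOTf, Et3N, CH2Cl2, −78 → 0 °C
Reagents that add atoms: tert-butyldimethylsilyl trifluoromethanesulfonate (CC(C)(C)[Si](C)(C)OS(=O)(=O)C(F)(F)F)
Why: Soft enolisation: O-silylation of the ketone and deprotonation at the α′ CH2 give the cross-conjugated 2-silyloxydiene; the Z enol ether is favoured because the E isomer forces the side chain against H-4 (allylic 1,3-strain), and the far less acidic Weinreb amide is not enolised.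

Step 10
Reactants: 16 (3S,5E,7Z)-3,7-bis[(tert-butyldimethylsilyl)oxy]-N-methoxy-11-[(4-methoxybenzyl)oxy]-N-methylundeca-5,7-dienamide; 17 (2-methylprop-1-en-1-yl)magnesium bromide
Product: 18 (6S,8E,10Z)-6,10-bis[(tert-butyldimethylsilyl)oxy]-14-[(4-methoxybenzyl)oxy]-2-methyltetradeca-2,8,10-trien-4-one
Conditions: Me2C=CHMgBr, THF, −20 → 0 °C; pH 7 phosphate buffer
Reagents that add atoms: (2-methylprop-1-en-1-yl)magnesium bromide (CC(C)=C[Mg]Br)
Why: Alkenyl Grignard acylation by the Weinreb amide; the chelated adduct prevents over-addition, the silyl dienol ether is inert to the reagent and the neutral quench preserves it.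

Step 11
Reactants: 18 (6S,8E,10Z)-6,10-bis[(tert-butyldimethylsilyl)oxy]-14-[(4-methoxybenzyl)oxy]-2-methyltetradeca-2,8,10-trien-4-one
Product: 19 (2S,4aS,6S,8aS)-3,6-bis[(tert-butyldimethylsilyl)oxy]-2-{3-[(4-methoxybenzyl)oxy]propyl}-1,1-dimethyl-1,2,4a,5,6,7-hexahydronaphthalen-8(8aH)-one (route numbering)
Conditions: PhMe (0.01 M), BHT (cat.), 160 °C, sealed tube (base-washed glass)
Reagents that add atoms: none
Why: Thermal type 1 intramolecular Diels–Alder reaction: a concerted, asynchronous [4+2] addition in which the HOMO of the 2-silyloxydiene (largest coefficient at C2) meets the LUMO of the enone (largest coefficient at C1); the closest known reactions are the cyclisations of 1,7,9-decatrien-3-ones and of tethered 2-silyloxydienes. Ring B is closed by the cycloaddition itself (bonds C1–C2 and C4a–C8a), and ring A closes in the same event as the six-membered tether ring through the C4a–C8a bond. C4a and C8a come out cis because the C8 carbonyl lies in the tether and sits under the diene (endo, boat-like tether). C2 is set by the Z enol ether: its side chain and C5 on the E alkene are both outside substituents and add suprafacially, so they end cis on ring B. The absolute sense is set by C6: in the boat-like endo tether its silyloxy group takes the bowsprit position, away from the flagpole H at C8a, which exposes one diene face. The step needs endo over exo and one π-face; the conjugated tether carbonyl, the s-cis β,β-dimethyl enone and the bulky silyloxy group provide these, and the tether fixes the regiochemistry. High dilution, BHT and base-washed glass suppress bimolecular addition and loss of the silyl enol ether; forming a quaternary carbon makes the reaction slow, hence 160 °C.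

Step 12
Reactants: 19 (2S,4aS,6S,8aS)-3,6-bis[(tert-butyldimethylsilyl)oxy]-2-{3-[(4-methoxybenzyl)oxy]propyl}-1,1-dimethyl-1,2,4a,5,6,7-hexahydronaphthalen-8(8aH)-one
Product: 20 the C8 alcohol of 19 (8-OH trans to H-8a expected; other centres unchanged)
Conditions: NaBH4, EtOH/THF, −20 °C
Reagents that add atoms: none
Why: Hydride reduction of the C8 ketone at low temperature is faster than enolisation toward C8a, so the cis fusion is kept; axial attack anti to the axial C1 substituent should give mainly the epimer shown, and either epimer serves because C8 is deoxygenated next.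

Step 13
Reactants: 20 the C8 alcohol of 19; 21 carbon disulfide; 22 iodomethane
Product: 23 O-(C8) S-methyl dithiocarbonate (xanthate) of 20
Conditions: NaH, CS2, then MeI, THF, 0 °C → rt
Reagents that add atoms: carbon disulfide (S=C=S); iodomethane (CI)
Why: Xanthate formation (alkoxide addition to CS2, S-methylation); the silyl enol ether and the ethers are stable to NaH.

Step 14
Reactants: 23 xanthate of 20
Product: 24 3,6-bis[(tert-butyldimethylsilyl)oxy]-2-{3-[(4-methoxybenzyl)oxy]propyl}-1,1-dimethyl-1,2,4a,5,6,7,8,8a-octahydronaphthalene (stereocentres as in 19)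
Conditions: Bu3SnH, AIBN (cat.), PhMe, 100 °C
Reagents that add atoms: none
Why: Barton–McCombie deoxygenation: the stannyl radical adds to C=S, β-scission gives the secondary C8 radical, which takes H from Bu3SnH; no alkene is placed for a favourable cyclisation.

Step 15
Reactants: 24 8-deoxy bis(silyl) compound
Product: 25 6-hydroxy-2-{3-[(4-methoxybenzyl)oxy]propyl}-1,1-dimethyloctahydronaphthalen-3(2H)-one (cis-fused; C2, C4a, C6, C8a as in 19)
Conditions: HF·pyridine, pyridine/THF, 0 °C → rt
Reagents that add atoms: none
Why: Fluoride cleaves both Si–O bonds; the enol released at C3 ketonises by protonation at C4, so C2 is not involved, and the buffered non-basic medium avoids enolisation toward C2.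

Step 16
Reactants: 25 6-hydroxy decalin-3-one
Product: 26 2-{3-[(4-methoxybenzyl)oxy]propyl}-1,1-dimethyloctahydronaphthalene-3,6-dione (cis-fused; C2, C4a, C8a as in 49)
Conditions: Dess–Martin periodinane, NaHCO3, CH2Cl2, 0 °C → rt
Reagents that add atoms: none
Why: Dess–Martin oxidation of the secondary alcohol under buffered, non-basic conditions that should not epimerise C2.

Step 17
Reactants: 26 decalin-3,6-dione; 27 dibromomethane
Product: 28 (2R,4aS,8aS)-2-{3-[(4-methoxybenzyl)oxy]propyl}-1,1-dimethyl-3,6-dimethylidenedecahydronaphthalene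
Conditions: Zn, CH2Br2, TiCl4, THF/CH2Cl2, 0 °C → rt
Reagents that add atoms: dibromomethane (BrCBr)
Why: Takai–Lombardo methylenation: the gem-dizinc/titanium reagent is non-basic and strongly oxophilic, so both ketones, including the hindered enolisable C3 ketone, should be converted without epimerisation at C2.

Step 18
Reactants: 28 bis(methylidene) PMB ether
Product: 29 3-(Dec)propan-1-ol
Conditions: DDQ, CH2Cl2/pH 7 buffer, 0 °C
Reagents that add atoms: none
Why: Oxidative PMB cleavage (hydride abstraction, hemiacetal hydrolysis); isolated 1,1-disubstituted alkenes are not oxidised by DDQ under these conditions.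

Step 19
Reactants: 29 3-(Dec)propan-1-ol
Product: 30 3-(Dec)propanal
Conditions: Dess–Martin periodinane, NaHCO3, CH2Cl2, 0 °C
Reagents that add atoms: none
Why: Mild, non-acidic oxidation of the primary alcohol to the aldehyde without alkene migration.

Step 20
Reactants: 30 3-(Dec)propanal; 31 dimethyl (1-diazo-2-oxopropyl)phosphonate
Product: 32 4-(Dec)but-1-yne
Conditions: K2CO3, MeOH, 0 °C → rt
Reagents that add atoms: dimethyl (1-diazo-2-oxopropyl)phosphonate (CC(=O)C(=[N+]=[N-])P(=O)(OC)OC)
Why: Seyferth–Gilbert homologation with the Ohira–Bestmann reagent: methanolysis frees the diazomethylphosphonate anion, which olefinates the aldehyde; loss of N2 and 1,2-shift give the terminal alkyne.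

Step 21
Reactants: 32 4-(Dec)but-1-yne; 33 trimethylaluminium; 34 paraformaldehyde
Product: 36 (2E)-3-methyl-5-(Dec)pent-2-en-1-ol, via alkenylalane 35 (not isolated)
Conditions: Me3Al, Cp2ZrCl2 (20 mol %), CH2Cl2, 0 °C → rt; then n-BuLi, THF, −78 °C; (CH2O)n, → rt
Reagents that add atoms: trimethylaluminium (C[Al](C)C); paraformaldehyde as formaldehyde (C=O)
Why: Negishi zirconium-catalysed carboalumination adds CH3 and Al syn across the terminal alkyne with methyl on the internal carbon; the ate complex is hydroxymethylated with retention, which fixes the E alkene; 1,1-disubstituted alkenes do not carboaluminate.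

Step 22
Reactants: 36 (2E)-3-methyl-5-(Dec)pent-2-en-1-ol; 37 tert-butyl hydroperoxide
Product: 38 {(2R,3R)-3-methyl-3-[2-(Dec)ethyl]oxiran-2-yl}methanol
Conditions: Ti(OiPr)4 (10 mol %), D-(−)-diethyl tartrate (12 mol %), t-BuOOH, 4 Å MS, CH2Cl2, −20 °C
Reagents that add atoms: tert-butyl hydroperoxide (CC(C)(C)OO)
Why: Sharpless asymmetric epoxidation; oxygen delivery is directed by the allylic hydroxyl, so the exocyclic alkenes are untouched, and the D-tartrate ligand selects the face that gives the (2R,3R) epoxy alcohol for this geraniol-type pattern.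

Step 23
Reactants: 38 (2R,3R)-epoxy alcohol; 39 hydrogen peroxide
Product: 40 (2R,3S)-3-hydroperoxy-3-methyl-5-(Dec)pentane-1,2-diol
Conditions: H2O2 (ethereal, dried over MgSO4), H3PMo12O40 (2 mol %), Et2O, 0 °C → rt
Reagents that add atoms: hydrogen peroxide (OO)
Why: Acid-catalysed perhydrolysis of the epoxide: H2O2 attacks the tertiary carbon, the site best able to carry positive charge, from the back, so C3′ is inverted to the configuration of the target; the strained, activated epoxide should react well before an unstrained alkene is protonated or epoxidised at this temperature.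

Step 24
Reactants: 40 (2R,3S)-hydroperoxy diol; 15 tert-butyldimethylsilyl trifluoromethanesulfonate
Product: 42 (2S)-2-[(tert-butyldimethylsilyl)peroxy]-2-methyl-4-(Dec)butanal, via hydroperoxy aldehyde 41 (not isolated)
Conditions: NaIO4, THF/pH 7 buffer, 0 °C; extract; then TBSOTf, 2,6-lutidine, CH2Cl2, −78 °C
Reagents that add atoms: tert-butyldimethylsilyl trifluoromethanesulfonate (CC(C)(C)[Si](C)(C)OS(=O)(=O)C(F)(F)F)
Why: Periodate glycol cleavage removes the hydroxymethyl carbon and leaves C4′ as an aldehyde with no α-hydrogen (C3′ cannot epimerise); immediate silylation of the acidic OOH blocks the dioxetane-type fragmentation open to α-hydroperoxy carbonyl compounds.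

Step 25
Reactants: 42 α-silylperoxy aldehyde; 43 (triphenylphosphoranylidene)acetaldehyde
Product: 44 (2E,4S)-4-[(tert-butyldimethylsilyl)peroxy]-4-methyl-6-(Dec)hex-2-enal
Conditions: Ph3P=CHCHO (1.1 equiv), PhMe, 70 °C
Reagents that add atoms: (triphenylphosphoranylidene)acetaldehyde (O=CC=P(c1ccccc1)(c1ccccc1)c1ccccc1)
Why: Wittig olefination with the stabilised formyl ylide gives the E enal; stabilised phosphoranes do not attack silyl peroxides, and the α-oxygen activates the hindered aldehyde.

Step 26
Reactants: 44 γ-silylperoxy enal
Product: 45 (4S)-4-[(tert-butyldimethylsilyl)peroxy]-4-methyl-6-(Dec)hexanal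
Conditions: Hantzsch ester (diethyl 2,6-dimethyl-1,4-dihydropyridine-3,5-dicarboxylate), Bn2NH2+ CF3CO2− (20 mol %), THF, rt
Reagents that add atoms: none
Why: Iminium-catalysed transfer hydrogenation: the dihydropyridine delivers hydride to the β-carbon of the iminium ion only, so the unconjugated alkenes and the peroxide are not reduced; C3′ has no hydrogen, so no dienamine can form.

Step 27
Reactants: 45 γ-silylperoxy aldehyde; 46 propanoyl chloride
Product: 47 (3R,4S)-4-{(3S)-3-[(tert-butyldimethylsilyl)peroxy]-3-methyl-5-(Dec)pentyl}-3-methyloxetan-2-one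
Conditions: EtCOCl, iPr2NEt, O-trimethylsilylquinine (10 mol %), LiClO4, CH2Cl2/Et2O, −78 °C
Reagents that add atoms: propanoyl chloride (CCC(=O)Cl)
Why: Catalytic asymmetric acyl halide–aldehyde cyclocondensation: methylketene forms a Z ammonium enolate with the alkaloid, which adds to the lithium-activated aldehyde through a closed transition state and lactonises to the cis lactone; the catalyst sets C7′ as in the target and C6′ as the epimer that the next step inverts.

Step 28
Reactants: 47 (3R,4S)-silylperoxy β-lactone
Product: 49 (2R)-2-{(3R,6S)-6-methyl-6-[2-(Dec)ethyl]-1,2-dioxan-3-yl}propanoic acid, via hydroperoxy lactone 48 (not isolated)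
Conditions: Bu4NF, THF (0.01 M), −40 → 0 °C; then cold 0.1 M HCl
Reagents that add atoms: none
Why: Proposed new method: fluoride removes the silyl group to give the tertiary peroxide anion, which is held within reach of the lactone C4 (C6′) and should open the strained ring by backside attack at that carbon (6-exo-tet SN2 with alkyl–oxygen cleavage and carboxylate as leaving group), inverting C6′ and releasing the acid; the closest known reactions are the SN2 opening of β-lactones at C4 by soft or weakly basic heteroatom nucleophiles with inversion and the base-mediated intramolecular alkylation of hydroperoxides by sulfonates to give 1,2-dioxanes; acyl attack is disfavoured because it would need an eight-membered perester.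

## Compound list

1 | δ-valerolactone (oxan-2-one) | O=C1CCCCO1 | starting material
2 | N,O-dimethylhydroxylamine hydrochloride | CNOC.Cl | starting material
3 | 5-hydroxy-N-methoxy-N-methylpentanamide | CON(C)C(=O)CCCCO | intermediate
4 | 4-methoxybenzyl chloride | COc1ccc(CCl)cc1 | starting material
5 | N-methoxy-5-[(4-methoxybenzyl)oxy]-N-methylpentanamide | CON(C)C(=O)CCCCOCc1ccc(OC)cc1 | intermediate
6 | vinylmagnesium bromide | C=C[Mg]Br | starting material
7 | 7-[(4-methoxybenzyl)oxy]hept-1-en-3-one | C=CC(=O)CCCCOCc1ccc(OC)cc1 | intermediate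
8 | ethyl (3R)-4-chloro-3-hydroxybutanoate | CCOC(=O)C[C@@H](O)CCl | starting material
9 | ethyl [(2R)-oxiran-2-yl]acetate | CCOC(=O)C[C@@H]1CO1 | intermediate
10 | ethyl (3S)-3-hydroxyhex-5-enoate | CCOC(=O)C[C@@H](O)CC=C | intermediate
11 | (3S)-3-hydroxy-N-methoxy-N-methylhex-5-enamide | CON(C)C(=O)C[C@@H](O)CC=C | intermediate
12 | tert-butyldimethylsilyl chloride | CC(C)(C)[Si](C)(C)Cl | starting material
13 | (3S)-3-[(tert-butyldimethylsilyl)oxy]-N-methoxy-N-methylhex-5-enamide | CON(C)C(=O)C[C@@H](O[Si](C)(C)C(C)(C)C)CC=C | intermediate
14 | (3S,5E)-3-[(tert-butyldimethylsilyl)oxy]-N-methoxy-11-[(4-methoxybenzyl)oxy]-N-methyl-7-oxoundec-5-enamide | CON(C)C(=O)C[C@@H](O[Si](C)(C)C(C)(C)C)C/C=C/C(=O)CCCCOCc1ccc(OC)cc1 | intermediate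
15 | tert-butyldimethylsilyl trifluoromethanesulfonate | CC(C)(C)[Si](C)(C)OS(=O)(=O)C(F)(F)F | starting material
16 | (3S,5E,7Z)-3,7-bis[(tert-butyldimethylsilyl)oxy]-N-methoxy-11-[(4-methoxybenzyl)oxy]-N-methylundeca-5,7-dienamide | CON(C)C(=O)C[C@@H](O[Si](C)(C)C(C)(C)C)C/C=C/C(O[Si](C)(C)C(C)(C)C)=C/CCCOCc1ccc(OC)cc1 | intermediate
17 | (2-methylprop-1-en-1-yl)magnesium bromide | CC(C)=C[Mg]Br | starting material
18 | (6S,8E,10Z)-6,10-bis[(tert-butyldimethylsilyl)oxy]-14-[(4-methoxybenzyl)oxy]-2-methyltetradeca-2,8,10-trien-4-one (precursor of the key step) | CC(C)=CC(=O)C[C@@H](O[Si](C)(C)C(C)(C)C)C/C=C/C(O[Si](C)(C)C(C)(C)C)=C/CCCOCc1ccc(OC)cc1 | intermediate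
19 | (2S,4aS,6S,8aS)-3,6-bis[(tert-butyldimethylsilyl)oxy]-2-{3-[(4-methoxybenzyl)oxy]propyl}-1,1-dimethyl-1,2,4a,5,6,7-hexahydronaphthalen-8(8aH)-one; cis-fused, H-2, H-4a and H-8a cis, 6-O trans to H-4a (product of the key step) | O=C1C[C@@H](O[Si](C)(C)C(C)(C)C)C[C@H]2C=C(O[Si](C)(C)C(C)(C)C)[C@@H](CCCOCc3ccc(OC)cc3)C(C)(C)[C@@H]12 | intermediate
20 | C8 alcohol of 19 (8-OH trans to H-8a; other centres as in 19) | O[C@H]1C[C@@H](O[Si](C)(C)C(C)(C)C)C[C@H]2C=C(O[Si](C)(C)C(C)(C)C)[C@@H](CCCOCc3ccc(OC)cc3)C(C)(C)[C@@H]12 | intermediate
21 | carbon disulfide | S=C=S | starting material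
22 | iodomethane | CI | starting material
23 | O-(C8) S-methyl dithiocarbonate of 20 | CSC(=S)O[C@H]1C[C@@H](O[Si](C)(C)C(C)(C)C)C[C@H]2C=C(O[Si](C)(C)C(C)(C)C)[C@@H](CCCOCc3ccc(OC)cc3)C(C)(C)[C@@H]12 | intermediate
24 | 3,6-bis[(tert-butyldimethylsilyl)oxy]-2-{3-[(4-methoxybenzyl)oxy]propyl}-1,1-dimethyl-1,2,4a,5,6,7,8,8a-octahydronaphthalene (C8 = CH2; stereocentres as in 19) | C1C[C@@H](O[Si](C)(C)C(C)(C)C)C[C@H]2C=C(O[Si](C)(C)C(C)(C)C)[C@@H](CCCOCc3ccc(OC)cc3)C(C)(C)[C@@H]12 | intermediate
25 | 6-hydroxy-2-{3-[(4-methoxybenzyl)oxy]propyl}-1,1-dimethyloctahydronaphthalen-3(2H)-one (cis-fused; stereocentres as in 19) | C1C[C@@H](O)C[C@H]2CC(=O)[C@@H](CCCOCc3ccc(OC)cc3)C(C)(C)[C@@H]12 | intermediate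
26 | 2-{3-[(4-methoxybenzyl)oxy]propyl}-1,1-dimethyloctahydronaphthalene-3,6-dione (cis-fused; C2, C4a, C8a as in 49) | O=C1CC[C@H]2[C@@H](C1)CC(=O)[C@@H](CCCOCc3ccc(OC)cc3)C2(C)C | intermediate
27 | dibromomethane | BrCBr | starting material
28 | (2R,4aS,8aS)-2-{3-[(4-methoxybenzyl)oxy]propyl}-1,1-dimethyl-3,6-dimethylidenedecahydronaphthalene | C=C1CC[C@H]2[C@@H](C1)CC(=C)[C@@H](CCCOCc3ccc(OC)cc3)C2(C)C | intermediate
29 | 3-(Dec)propan-1-ol | C=C1CC[C@H]2[C@@H](C1)CC(=C)[C@@H](CCCO)C2(C)C | intermediate
30 | 3-(Dec)propanal | C=C1CC[C@H]2[C@@H](C1)CC(=C)[C@@H](CCC=O)C2(C)C | intermediate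
31 | dimethyl (1-diazo-2-oxopropyl)phosphonate | CC(=O)C(=[N+]=[N-])P(=O)(OC)OC | starting material
32 | 4-(Dec)but-1-yne | C=C1CC[C@H]2[C@@H](C1)CC(=C)[C@@H](CCC#C)C2(C)C | intermediate
33 | trimethylaluminium | C[Al](C)C | starting material
34 | paraformaldehyde (as formaldehyde) | C=O | starting material
35 | dimethyl[(1E)-2-methyl-4-(Dec)but-1-en-1-yl]alane | C=C1CC[C@H]2[C@@H](C1)CC(=C)[C@@H](CC/C(C)=C/[Al](C)C)C2(C)C | intermediate
36 | (2E)-3-methyl-5-(Dec)pent-2-en-1-ol | C=C1CC[C@H]2[C@@H](C1)CC(=C)[C@@H](CC/C(C)=C/CO)C2(C)C | intermediate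
37 | tert-butyl hydroperoxide | CC(C)(C)OO | starting material
38 | {(2R,3R)-3-methyl-3-[2-(Dec)ethyl]oxiran-2-yl}methanol | C=C1CC[C@H]2[C@@H](C1)CC(=C)[C@@H](CC[C@@]3(C)O[C@@H]3CO)C2(C)C | intermediate
39 | hydrogen peroxide | OO | starting material
40 | (2R,3S)-3-hydroperoxy-3-methyl-5-(Dec)pentane-1,2-diol | C=C1CC[C@H]2[C@@H](C1)CC(=C)[C@@H](CC[C@](C)(OO)[C@H](O)CO)C2(C)C | intermediate
41 | (2S)-2-hydroperoxy-2-methyl-4-(Dec)butanal | C=C1CC[C@H]2[C@@H](C1)CC(=C)[C@@H](CC[C@](C)(OO)C=O)C2(C)C | intermediate
42 | (2S)-2-[(tert-butyldimethylsilyl)peroxy]-2-methyl-4-(Dec)butanal | C=C1CC[C@H]2[C@@H](C1)CC(=C)[C@@H](CC[C@](C)(OO[Si](C)(C)C(C)(C)C)C=O)C2(C)C | intermediate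
43 | (triphenylphosphoranylidene)acetaldehyde | O=CC=P(c1ccccc1)(c1ccccc1)c1ccccc1 | starting material
44 | (2E,4S)-4-[(tert-butyldimethylsilyl)peroxy]-4-methyl-6-(Dec)hex-2-enal | C=C1CC[C@H]2[C@@H](C1)CC(=C)[C@@H](CC[C@](C)(OO[Si](C)(C)C(C)(C)C)/C=C/C=O)C2(C)C | intermediate
45 | (4S)-4-[(tert-butyldimethylsilyl)peroxy]-4-methyl-6-(Dec)hexanal | C=C1CC[C@H]2[C@@H](C1)CC(=C)[C@@H](CC[C@](C)(OO[Si](C)(C)C(C)(C)C)CCC=O)C2(C)C | intermediate
46 | propanoyl chloride | CCC(=O)Cl | starting material
47 | (3R,4S)-4-{(3S)-3-[(tert-butyldimethylsilyl)peroxy]-3-methyl-5-(Dec)pentyl}-3-methyloxetan-2-one (cis) | C=C1CC[C@H]2[C@@H](C1)CC(=C)[C@@H](CC[C@](C)(OO[Si](C)(C)C(C)(C)C)CC[C@H]3[C@@H](C)C(=O)O3)C2(C)C | intermediate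
48 | (3R,4S)-4-[(3S)-3-hydroperoxy-3-methyl-5-(Dec)pentyl]-3-methyloxetan-2-one | C=C1CC[C@H]2[C@@H](C1)CC(=C)[C@@H](CC[C@](C)(OO)CC[C@H]3[C@@H](C)C(=O)O3)C2(C)C | intermediate
49 | (2R)-2-{(3R,6S)-6-methyl-6-[2-(Dec)ethyl]-1,2-dioxan-3-yl}propanoic acid | C=C1CC[C@H]2[C@@H](C1)CC(=C)[C@@H](CC[C@@]1(C)CC[C@H]([C@@H](C)C(=O)O)OO1)C2(C)C | target

## Step count and least certain steps

Total: 28 steps. Longest linear sequence: 25 steps (8 → 49, steps 4–28); the vinyl ketone 7 takes 3 steps (1–3).

Step 28 (Proposed new method).
- What may go wrong: attack of the peroxide anion or of fluoride at the acyl carbon instead of C6′; β-elimination of the lactone to an unsaturated acid; base-induced cleavage of the new dioxane through H-6′; intermolecular opening.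
- Fallback with known chemistry, from 45 back to 49: Evans syn aldol of 45 with (4R)-4-benzyl-3-propanoyl-1,3-oxazolidin-2-one (Bu2BOTf, iPr2NEt, CH2Cl2, −78 → 0 °C) gives the syn-aldol imide F1, with C7′ as in the target and the C6′ hydroxyl in the configuration to be inverted. NaBH4 in THF/H2O removes the auxiliary to give the 1,3-diol F2. TBSCl/imidazole protects the primary hydroxyl as the silyl ether F3. MsCl/Et3N gives the secondary mesylate F4. Bu4NF then removes both silyl groups, and the peroxide anion displaces the mesylate (6-exo-tet, inversion; intramolecular alkylation of a hydroperoxide) to give the dioxane alcohol F5. TEMPO/PhI(OAc)2 in aqueous MeCN oxidises the primary alcohol to the acid 49.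

Step 11 (key step).
- What may go wrong: slow cycloaddition at the β,β-disubstituted terminus, so that thermal loss of the silyl enol ether or β-elimination of the C6 silyloxy group competes; erosion of facial selectivity if a chair-like endo tether competes with the boat-like one; some exo addition.
- First adjustment: Lewis acid acceleration with Me2AlCl at low temperature.
- Fallback that changes the approach, from 16 back to 19: acylate prop-1-ynylmagnesium bromide with 16 to give the ynone F6. The alkynone is a far more reactive dienophile with no endo/exo question, and cyclises in toluene at about 110 °C to the cross-conjugated cyclohexadienone F7; C2 and C4a are set cis by the diene geometry, and the silyloxy group is equatorial on a chair-like tether. Conjugate addition of Me2CuLi/Me3SiCl then installs the second methyl group at C1, and kinetic protonation of the C8a enolate from the convex face is expected to give the cis-fused ketone 19.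

Step 24.
- What may go wrong: fragmentation of the free α-hydroperoxy aldehyde (attack of OOH on its own carbonyl, then C–C cleavage to the methyl ketone) before it is silylated; incomplete chemoselectivity of silylation.
- Fallback, from 40 back to 44: after the periodate cleavage of 40, treat the crude aldehyde directly with the stabilised ylide 43, which does not reduce hydroperoxides, to give the γ-hydroperoxy enal F9. Only then silylate (TBSOTf, 2,6-lutidine) to reach 44.

Step 25.
- What may go wrong: slow olefination of the α-quaternary aldehyde and a second olefination of the less hindered enal product.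
- Fallback, from 42 back to 44: Horner–Wadsworth–Emmons reaction with triethyl phosphonoacetate (LiCl, DBU, MeCN) gives the E enoate F10. iBu2AlH at −78 °C gives the allylic alcohol F11, and MnO2 gives the enal 44.

Step 17.
- What may go wrong: incomplete methylenation of the hindered C3 ketone; epimerisation at C2 during a prolonged reaction; migration of an exocyclic alkene on acidic work-up.
- Fallback, from 26 back to 28: Peterson olefination in two operations. Double addition of Me3SiCH2Li/CeCl3 (THF, −78 °C; the organocerium reagent is non-basic) gives the bis(β-hydroxysilane) F8. Elimination with aqueous HF in MeCN gives 28.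

## Further compounds

F1 | step 28 | (4R)-4-benzyl-3-{(2R,3S,6S)-6-[(tert-butyldimethylsilyl)peroxy]-3-hydroxy-2,6-dimethyl-8-(Dec)octanoyl}-1,3-oxazolidin-2-one | C=C1CC[C@H]2[C@@H](C1)CC(=C)[C@@H](CC[C@](C)(OO[Si](C)(C)C(C)(C)C)CC[C@H](O)[C@@H](C)C(=O)N3[C@H](Cc4ccccc4)COC3=O)C2(C)C
F2 | step 28 | 1,3-diol from reductive removal of the auxiliary of F1 (C8′ = CH2OH) | C=C1CC[C@H]2[C@@H](C1)CC(=C)[C@@H](CC[C@](C)(OO[Si](C)(C)C(C)(C)C)CC[C@H](O)[C@@H](C)CO)C2(C)C
F3 | step 28 | primary tert-butyldimethylsilyl ether of F2 | C=C1CC[C@H]2[C@@H](C1)CC(=C)[C@@H](CC[C@](C)(OO[Si](C)(C)C(C)(C)C)CC[C@H](O)[C@@H](C)CO[Si](C)(C)C(C)(C)C)C2(C)C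
F4 | step 28 | C6′ methanesulfonate of F3 | C=C1CC[C@H]2[C@@H](C1)CC(=C)[C@@H](CC[C@](C)(OO[Si](C)(C)C(C)(C)C)CC[C@H](OS(C)(=O)=O)[C@@H](C)CO[Si](C)(C)C(C)(C)C)C2(C)C
F5 | step 28 | (2S)-2-{(3R,6S)-6-methyl-6-[2-(Dec)ethyl]-1,2-dioxan-3-yl}propan-1-ol | C=C1CC[C@H]2[C@@H](C1)CC(=C)[C@@H](CC[C@@]1(C)CC[C@H]([C@@H](C)CO)OO1)C2(C)C
F6 | step 11 | (6S,8E,10Z)-6,10-bis[(tert-butyldimethylsilyl)oxy]-14-[(4-methoxybenzyl)oxy]tetradeca-8,10-dien-2-yn-4-one | CC#CC(=O)C[C@@H](O[Si](C)(C)C(C)(C)C)C/C=C/C(O[Si](C)(C)C(C)(C)C)=C/CCCOCc1ccc(OC)cc1
F7 | step 11 | 3,6-bis[(tert-butyldimethylsilyl)oxy]-2-{3-[(4-methoxybenzyl)oxy]propyl}-1-methyl-4a,5,6,7-tetrahydronaphthalen-8(2H)-one (C1=C8a enone; C2, C4a, C6 as in 19) | O=C1C[C@@H](O[Si](C)(C)C(C)(C)C)C[C@H]2C=C(O[Si](C)(C)C(C)(C)C)[C@@H](CCCOCc3ccc(OC)cc3)C(C)=C12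
F8 | step 17 | 3,6-bis[(trimethylsilyl)methyl]decalin-3,6-diol from 26 (carbinol epimers; C2, C4a, C8a as in 26) | C[Si](C)(C)CC1(O)CC[C@H]2[C@@H](C1)CC(O)(C[Si](C)(C)C)[C@@H](CCCOCc3ccc(OC)cc3)C2(C)C
F9 | step 24 | (2E,4S)-4-hydroperoxy-4-methyl-6-(Dec)hex-2-enal | C=C1CC[C@H]2[C@@H](C1)CC(=C)[C@@H](CC[C@](C)(OO)/C=C/C=O)C2(C)C
F10 | step 25 | ethyl (2E,4S)-4-[(tert-butyldimethylsilyl)peroxy]-4-methyl-6-(Dec)hex-2-enoate | C=C1CC[C@H]2[C@@H](C1)CC(=C)[C@@H](CC[C@](C)(OO[Si](C)(C)C(C)(C)C)/C=C/C(=O)OCC)C2(C)C
F11 | step 25 | (2E,4S)-4-[(tert-butyldimethylsilyl)peroxy]-4-methyl-6-(Dec)hex-2-en-1-ol | C=C1CC[C@H]2[C@@H](C1)CC(=C)[C@@H](CC[C@](C)(OO[Si](C)(C)C(C)(C)C)/C=C/CO)C2(C)C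
A1 | alternative 1 | 2-(trimethylsilyloxy)buta-1,3-diene | C=CC(=C)O[Si](C)(C)C
A2 | alternative 1 | (5R)-5-(l-menthyloxy)furan-2(5H)-one | O=C1C=C[C@H](O[C@@H]2C[C@H](C)CC[C@H]2C(C)C)O1
A3 | alternative 1 | cis-fused bicyclic lactone acetal with C6 silyl enol ether | C[Si](C)(C)OC1=CC[C@H]2[C@@H](C1)[C@H](O[C@@H]3C[C@H](C)CC[C@H]3C(C)C)OC2=O
A4 | alternative 2 | Se-phenyl selenoester of the cis-cyclohexane with C6 ketal, C4a acetic arm and C8a C(CH3)2–CH=CH–CO2CH3 arm | O1CCOC12CC[C@@H]([C@@H](C2)CC(=O)[Se]c3ccccc3)C(C)(C)/C=C/C(=O)OC
A5 | alternative 2 | cis-decalin-3-one with C6 ketal and C2 acetate arm | O1CCOC12CC[C@H]3[C@@H](C2)CC(=O)[C@@H](CC(=O)OC)C3(C)C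
A6 | alternative 3 | Z ten-membered allylic lactone with C6 silyloxy group | O=C1CC[C@H](O[Si](C)(C)C(C)(C)C)CC/C=C(/C)CO1
A7 | alternative 3 | cis-2-isopropenyl-5-silyloxycyclohexanecarboxylic acid | OC(=O)[C@@H]1C[C@H](O[Si](C)(C)C(C)(C)C)CC[C@@H]1C(C)=C
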